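Chain numbering: C1 = OCH2, C14 = stereocentre, C16 = chain end. Retrosynthetic cuts, in order: the two ArO–CH2Ph bonds of a benzyl-masked catechol, then C6–C7 in the middle of the chain, then the acyl C–O bond of the ester (left half) and C12–C13 (right half).
Forward: a C5 chiral-pool Grignard reagent is joined to a C6 bromochloride (C12–C13) and the chloride is exchanged for iodide. Separately the protected acid is esterified with hex-5-en-1-ol. The C11 iodide and the alkenyl ester are united at C6–C7, and the benzyl groups are removed last. No ring is formed.
Enabling feature: C2–C13 is an unbranched, heteroatom-free run of twelve CH2 groups, so a cut at C6–C7 leaves two primary carbons. C6 can be reached as a primary alkylnickel from a terminal C5=C6 alkene, and C7 as a primary radical from a C–I bond. Five CH2 groups separate the ester O from C6, C14 lies seven bonds from C7, and the benzene ring is a spectator once O-2 and O-3 are benzylated.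
Idea of the key event: neither carbon is a preformed nucleophile. A nickel hydride reverses the polarity of the alkene terminus in situ and the iodide enters as a radical, so the complete aryl ester half can be carried into the coupling.
Stereochemistry: the only stereocentre, C14 (S), is bought with (S)-1-bromo-2-methylbutane. No bond to it is made or broken, and it lies in the half that the nickel hydride never touches.

Key step: step 4

Remark: (S)-1-bromo-2-methylbutane, 1-bromo-6-chlorohexane, 2,3-bis(benzyloxy)benzoic acid and hex-5-en-1-ol are taken as catalogue compounds.

Step 1
Reactants: 1 (S)-1-bromo-2-methylbutane; 2 1-bromo-6-chlorohexane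
Product: 4 (S)-1-chloro-8-methyldecane, via (S)-2-methylbutylmagnesium bromide 3 (not isolated)
Conditions: Mg, THF, 40 °C; then 2 (1.0 equiv), Li2CuCl4 (3 mol %), THF, −10 °C → rt
Reagents that add atoms: magnesium, [Mg] (retained in intermediate 3 only)
Why: Copper-catalysed (Kochi-type) Grignard–alkyl halide cross-coupling, in which the primary C–Br bond of 2 should react far faster than its C–Cl bond so that no excess of 2 is needed, while the stereocentre, β to magnesium, takes part in no bond change.

Step 2
Reactants: 4 (S)-1-chloro-8-methyldecane
Product: 5 (S)-1-iodo-8-methyldecane
Conditions: NaI (3 equiv), 2-butanone, reflux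
Reagents that add atoms: sodium iodide, [Na+].[I-]
Why: Finkelstein halide exchange (SN2 at an unhindered primary carbon) driven by precipitation of the sodium chloride, with the remote stereocentre untouched.

Step 3
Reactants: 6 2,3-bis(benzyloxy)benzoic acid; 7 hex-5-en-1-ol
Product: 8 hex-5-en-1-yl 2,3-bis(benzyloxy)benzoate
Conditions: DCC (1.1 equiv), DMAP (10 mol %), CH2Cl2, 0 °C → rt
Reagents that add atoms: none
Why: Steglich esterification, in which DMAP intercepts the O-acylisourea as an acylpyridinium ion that the unhindered primary alcohol attacks, while the benzyl ethers and the terminal alkene are inert.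

Step 4
Reactants: 5 (S)-1-iodo-8-methyldecane; 8 hex-5-en-1-yl 2,3-bis(benzyloxy)benzoate
Product: 9 (S)-14-methylhexadecyl 2,3-bis(benzyloxy)benzoate
Conditions: 5 (1.0 equiv), 8 (1.5 equiv), NiBr2·diglyme (10 mol %), 4,4'-di-tert-butyl-2,2'-bipyridine (15 mol %), (EtO)2MeSiH (2.5 equiv), Na2CO3 (2 equiv), DMA, 25 °C
Reagents that add atoms: none
Why: A bipyridine-ligated Ni–H species, generated from the nickel(II) salt and carbonate-activated (EtO)2MeSiH, should insert the terminal C5=C6 alkene of 8 anti-Markovnikov to place nickel on primary C6, while low-valent nickel abstracts iodine from 5 to release the primary C7 radical; capture of that radical by the alkylnickel and reductive elimination from the dialkylnickel(III) forms C6–C7 and returns nickel to the cycle. The closest known reaction type is the NiH-catalysed reductive anti-Markovnikov hydroalkylation (olefin hydrocarbonation) of unactivated terminal alkenes with unactivated primary alkyl iodides, which runs at room temperature and tolerates esters and ethers. It unites an electrophilic C–I carbon with an alkene terminus that is no nucleophile, the silane supplying both electrons and the hydrogen at C5, so that no stoichiometric organometallic ever meets the benzoate carbonyl. No ring is closed and no stereocentre is created; C14 rides in the iodide half, which never passes through Ni–H insertion or β-hydride elimination before the bond forms, so chain walking cannot reach it. The step needs cross- over homo-coupling, secured by the orthogonal activation of the partners (only the alkene inserts into Ni–H, only the C–I bond is opened by halogen abstraction), and linear over branched alkylation, secured by the unhindered monosubstituted alkene, whose four-CH2 spacer keeps the ester carbonyl too far away to stabilise a secondary alkylnickel chelate and whose secondary insertion product can revert by β-hydride elimination. Benzylation of O-2 and O-3 removes the acidic, nickel-chelating catechol that would otherwise quench the Ni–H species.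

Step 5
Reactants: 9 (S)-14-methylhexadecyl 2,3-bis(benzyloxy)benzoate
Product: 10 gentiside C, (S)-14-methylhexadecyl 2,3-dihydroxybenzoate
Conditions: H2 (1 atm), 10 % Pd/C, EtOAc, rt
Reagents that add atoms: none
Why: Heterogeneous hydrogenolysis of the two aryl benzyl ethers, to which the alkyl benzoate, the saturated chain and C14 are inert, in a non-nucleophilic solvent that excludes transesterification.

Compound list
1 | (S)-1-bromo-2-methylbutane | CC[C@H](C)CBr | starting material
2 | 1-bromo-6-chlorohexane | ClCCCCCCBr | starting material
3 | (S)-2-methylbutylmagnesium bromide | CC[C@H](C)C[Mg]Br | intermediate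
4 | (S)-1-chloro-8-methyldecane | CC[C@H](C)CCCCCCCCl | intermediate
5 | (S)-1-iodo-8-methyldecane | CC[C@H](C)CCCCCCCI | intermediate
6 | 2,3-bis(benzyloxy)benzoic acid | OC(=O)c1cccc(OCc2ccccc2)c1OCc1ccccc1 | starting material
7 | hex-5-en-1-ol | C=CCCCCO | starting material
8 | hex-5-en-1-yl 2,3-bis(benzyloxy)benzoate | C=CCCCCOC(=O)c1cccc(OCc2ccccc2)c1OCc1ccccc1 | intermediate
9 | (S)-14-methylhexadecyl 2,3-bis(benzyloxy)benzoate | CC[C@H](C)CCCCCCCCCCCCCOC(=O)c1cccc(OCc2ccccc2)c1OCc1ccccc1 | intermediate
10 | gentiside C, (S)-14-methylhexadecyl 2,3-dihydroxybenzoate | CC[C@H](C)CCCCCCCCCCCCCOC(=O)c1cccc(O)c1O | target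

Total step count: 5. Longest linear sequence: 4 (steps 1, 2, 4, 5).

Most likely to fail, first: step 4. Hydrodehalogenation and homocoupling of the iodide may outrun the cross-coupling. So may isomerisation, hydrogenation or hydrosilylation of the alkene. The fallback separates hydride delivery from C–C bond formation and uses a preformed organoboron nucleophile. It sets out from 8 (with 5 as partner) and comes back to the route at 9. Alkene 8 is hydroborated with 9-BBN-H (THF, 0 °C → rt) to give 6-(9-borabicyclo[3.3.1]nonan-9-yl)hexyl 2,3-bis(benzyloxy)benzoate F1. This is coupled in the same flask with iodide 5 in a B-alkyl Suzuki–Miyaura reaction under a bulky trialkylphosphine palladium catalyst (Pd(OAc)2, PCy3, K3PO4·H2O, THF, rt) to give 9.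

Second: step 1. Wurtz-type homocoupling during magnesium insertion may erode the conversion into the cross-coupled chain, as may halogen–metal exchange or β-hydride loss at copper. The fallback replaces magnesium and copper by an acetylide SN2 alkylation. It sets out from 1 and comes back to the route at 5, so that step 2 is bypassed as well. Bought hex-5-yn-1-ol (C#CCCCCO) is doubly deprotonated (n-BuLi, 2 equiv, THF/DMPU, −78 → 0 °C) to dilithiated hex-5-yn-1-ol F2. Its carbon terminus is alkylated by bromide 1 to give, after aqueous work-up, (S)-8-methyldec-5-yn-1-ol F3. Hydrogenation over PtO2 (H2, EtOAc, rt), chosen to limit double-bond migration towards the stereocentre, gives (S)-8-methyldecan-1-ol F4. An Appel-type iodination (I2, PPh3, imidazole, CH2Cl2, 0 °C) then gives 5.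

Third: step 5. Traces of iodide, nickel or bipyridine carried over from the key step may poison the palladium surface and stall the reaction at the mono-benzyl stage. Slow filtration in air may also oxidise the liberated catechol. The fallback replaces hydrogenolysis by a metal-free Lewis-acid cleavage. It sets out from 9 and comes back to the route at 10. The conditions are BCl3 with pentamethylbenzene as benzyl cation scavenger (CH2Cl2, −78 °C), then a methanol quench, which a primary alkyl benzoate should survive. This fallback makes no new compound (F0).

Further compounds
F1 | step 4 | 6-(9-borabicyclo[3.3.1]nonan-9-yl)hexyl 2,3-bis(benzyloxy)benzoate | O=C(OCCCCCCB1C2CCCC1CCC2)c1cccc(OCc2ccccc2)c1OCc1ccccc1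
F2 | step 1 | dilithiated hex-5-yn-1-ol | [Li]C#CCCCCO[Li]
F3 | step 1 | (S)-8-methyldec-5-yn-1-ol | CC[C@H](C)CC#CCCCCO
F4 | step 1 | (S)-8-methyldecan-1-ol | CC[C@H](C)CCCCCCCO
F0 | step 5 | none | none
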